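## Retrosynthetic overview
1. Ring numbering: C1 = quaternary oxirane carbon bearing CH2OBz, C2 = CH(OBz), C3 = CH(OH), C4=C5, C6 = oxirane CH.
2. Cut C1–C6 and C6–O together. The precursor is an acyclic ketone carrying a (Z)-allyl sulfonium ylide (intramolecular ylide epoxy-annulation).
3. Ring order: the carbocycle closes first (ylide C6 onto ketone C1). The oxirane then closes from the same betaine in the same operation. Before this step the only rings are the phenyls.
4. The sulfonium salt comes from a (Z)-allyl chloride. The C2–C3 bond comes from a reagent-controlled syn boron aldol of 1,3-dibenzoyloxyacetone with (Z)-4-chlorobut-2-enal. This aldol places both benzoates and the free C3–OH directly, with no protecting groups.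
5. Building blocks: dihydroxyacetone with benzoyl chloride, and cis-2-butene-1,4-diol, which supplies the cis C4=C5.

Assumption: (−)-Ipc2BOTf (from (+)-α-pinene) sends its Z-enol borinate to the Si face of the aldehyde, the sense these ligands show in allylboration; the first batch of 8 is checked by Mosher esters, and the antipodal reagent is equally available.

## Route

Step 1
Reactants: 1 1,3-dihydroxyacetone
Product: 2 2-oxopropane-1,3-diyl dibenzoate (1,3-dibenzoyloxyacetone)
Conditions: BzCl (2.2 equiv), pyridine, CH2Cl2, 0 °C → rt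
Reagents that add atoms: benzoyl chloride, O=C(Cl)c1ccccc1
Why: Pyridine-mediated O-acylation (Einhorn type), in which the commercial hemiketal dimer reverts to the monomeric ketone and only its two primary hydroxyls can be benzoylated, no stereocentre being involved.

Step 2
Reactants: 3 (Z)-but-2-ene-1,4-diol
Product: 4 (Z)-4-chlorobut-2-en-1-ol
Conditions: SOCl2 (1.0 equiv), pyridine (1.0 equiv), Et2O, 0 °C → rt; distil
Reagents that add atoms: thionyl chloride, O=S(Cl)Cl
Why: Chlorodehydroxylation through the chlorosulfite, collapsed by chloride in an SN2 sense so that the cis alkene is kept, and with one equivalent of SOCl2 the monochloride is the main product, which distillation frees from diol and dichloride; no stereocentre is formed.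

Step 3
Reactants: 4 (Z)-4-chlorobut-2-en-1-ol
Product: 5 (Z)-4-chlorobut-2-enal
Conditions: activated MnO2 (15 equiv), CH2Cl2, 0 °C, dark, 1–2 h; filter (Celite), dry over 4 Å sieves, use the cold solution at once
Reagents that add atoms: none
Why: Heterogeneous MnO2 oxidation of an allylic alcohol is neutral and free of the amines and acids that isomerise cis-enals, so the Z geometry needed for ring closure is carried into 5 as long as the solution stays cold and is used directly.

Step 4
Reactants: 2 2-oxopropane-1,3-diyl dibenzoate; 5 (Z)-4-chlorobut-2-enal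
Product: 8 (3S,4R,5Z)-7-chloro-4-hydroxy-2-oxohept-5-ene-1,3-diyl dibenzoate, via Z-enol diisopinocampheylborinate 6 (not isolated), via boron aldolate 7 (not isolated)
Conditions: 2, (−)-Ipc2BOTf (1.3 equiv), i-Pr2NEt (1.5 equiv), CH2Cl2, −78 °C, 3 h; 5 (1.3 equiv), −78 → −40 °C, 12 h; MeOH, pH 7 buffer, 30% H2O2, 0 °C
Reagents that add atoms: none
Why: Reagent-controlled boron aldol reaction (Paterson type), in which triflate plus hindered amine enolises the symmetric ketone to Z-enol borinate 6, the Zimmerman–Traxler chair turns Z geometry into the 3,4-syn (threo) pair, and the (−)-Ipc ligands direct attack to the Si face of 5, setting C3 (S) and C4 (R) (ring C2 and C3), while buffered H2O2 cleaves aldolate 7 without touching benzoates, ketone or allylic chloride.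

Step 5
Reactants: 8 (3S,4R,5Z)-7-chloro-4-hydroxy-2-oxohept-5-ene-1,3-diyl dibenzoate
Product: 12 [(1S,2S,3R,6S)-2-(benzoyloxy)-3-hydroxy-7-oxabicyclo[4.1.0]hept-4-en-1-yl]methyl benzoate (target), via sulfonium tetrafluoroborate 9 (not isolated), via allyl ylide 10 (not isolated), via betaine 11 (not isolated)
Conditions: tetrahydrothiophene (5 equiv), NaBF4 (1.5 equiv), MeCN, 30 °C, dark, 24 h; then dilute with CH2Cl2 (1:5), −78 °C, phosphazene base P2-Et (1.05 equiv), → −20 °C; pH 7 buffer; chromatography, recrystallise to raise ee
Reagents that add atoms: none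
Why: Proposed new method: SN2 capture of the allylic chloride by the sulfide and metal-free deprotonation of the most acidic C–H (allylic sulfonium, more acidic in aprotic medium than the ketone α-C–H and far more than the O–H, whose poor leaving-group ability also blocks vinylogous elimination) give Z-allyl ylide 10, whose carbanion is held by the cis alkene within reach of the doubly α-acyloxy-activated ketone and adds in an allowed 6-(enolendo-like)-exo-trig mode through a half-chair in which the free C3–OH hydrogen-bonds to the developing C1 alkoxide and the C2–OBz dipole lies anti to C=O (Cornforth type), so that O1 ends cis to O3 and trans to OBz, and only betaine 11 with O− and S+ antiperiplanar collapses by 3-exo-tet displacement with inversion at C6 to the cis-fused vinyl oxirane, setting C1 (S) and C6 (S) together and closing carbocycle and oxirane in one operation; the closest known reaction types are the intramolecular Johnson–Corey–Chaykovsky epoxidation and the epoxy-annulation of butadienylsulfonium salts with keto enolates.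

## Compound list
1 | 1,3-dihydroxyacetone (bought as its crystalline dimer, which reverts to the monomer in pyridine) | OCC(=O)CO | starting material
2 | 2-oxopropane-1,3-diyl dibenzoate | O=C(COC(=O)c1ccccc1)COC(=O)c1ccccc1 | intermediate
3 | (Z)-but-2-ene-1,4-diol | OC/C=C\CO | starting material
4 | (Z)-4-chlorobut-2-en-1-ol | OC/C=C\CCl | intermediate
5 | (Z)-4-chlorobut-2-enal | O=C/C=C\CCl | intermediate
6 | (Z)-2-[bis((−)-isopinocampheyl)boryloxy]prop-1-ene-1,3-diyl dibenzoate (OB and OBz cis) | O=C(OC/C(OB([C@@H]1C[C@@H]2C[C@H]([C@H]1C)C2(C)C)[C@@H]1C[C@@H]2C[C@H]([C@H]1C)C2(C)C)=C/OC(=O)c1ccccc1)c1ccccc1 | intermediate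
7 | O-bis((−)-isopinocampheyl)boryl derivative of 8 (boron aldolate) | O=C(OCC(=O)[C@@H](OC(=O)c1ccccc1)[C@H](OB([C@@H]1C[C@@H]2C[C@H]([C@H]1C)C2(C)C)[C@@H]1C[C@@H]2C[C@H]([C@H]1C)C2(C)C)/C=C\CCl)c1ccccc1 | intermediate
8 | (3S,4R,5Z)-7-chloro-4-hydroxy-2-oxohept-5-ene-1,3-diyl dibenzoate (heptene C2–C7 become ring C1–C6) | O=C(OCC(=O)[C@@H](OC(=O)c1ccccc1)[C@H](O)/C=C\CCl)c1ccccc1 | intermediate
9 | 1-[(2Z,4R,5S)-5,7-bis(benzoyloxy)-4-hydroxy-6-oxohept-2-en-1-yl]tetrahydrothiophenium tetrafluoroborate | O=C(OCC(=O)[C@@H](OC(=O)c1ccccc1)[C@H](O)/C=C\C[S+]1CCCC1)c1ccccc1.F[B-](F)(F)F | intermediate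
10 | allyl ylide of 9 (carbanion on the S-bound allylic carbon, Z alkene kept) | O=C(OCC(=O)[C@@H](OC(=O)c1ccccc1)[C@H](O)/C=C\[CH-][S+]1CCCC1)c1ccccc1 | intermediate
11 | cyclohexene betaine: C1 alkoxide cis to C3–OH and trans to C2–OBz, C6 sulfonium trans to the alkoxide | O=C(OC[C@]1([O-])[C@H]([S+]2CCCC2)C=C[C@@H](O)[C@@H]1OC(=O)c1ccccc1)c1ccccc1 | intermediate
12 | [(1S,2S,3R,6S)-2-(benzoyloxy)-3-hydroxy-7-oxabicyclo[4.1.0]hept-4-en-1-yl]methyl benzoate | O=C(OC[C@]12O[C@H]1C=C[C@@H](O)[C@@H]2OC(=O)c1ccccc1)c1ccccc1 | target

Total step count: 5. Longest linear sequence: 4 (3 → 4 → 5 → 8 → 12).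

## Steps most likely to fail

**Step 5.** There are four failure modes:
- O-alkylation to a 2,5-dihydrofuran.
- Z→E leakage of the sulfonium salt.
- [2,3]-shift of the ylide formed on a ring CH2 of the sulfide.
- Closure on the wrong ketone face.

The fallback sets out from 8 and comes back at 12. It closes the rings one at a time by olefination and oxygenation. PPh3 in MeCN replaces the sulfide and gives the allyl phosphonium chloride F1. P2-Et in CH2Cl2 (−78 °C → rt) triggers an intramolecular Wittig reaction with the ketone and gives the trans-dihydrodiol-type cyclohexadiene F2. Photooxygenation follows (O2, tetraphenylporphyrin, visible light, CH2Cl2, −30 °C). Singlet oxygen adds across C1/C4 on the face that carries the C3–OH (hydrogen-bond direction) and is free of the C2–OBz, giving the endoperoxide F3. P(OMe)3 attacks the less hindered peroxide oxygen on C4. The C1 alkoxide then closes on C6 in an SN2' sense and delivers 12.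

**Step 4.** The risks are modest ee or dr with the diacyloxy ketone, and Lewis-acid isomerisation of 5. The fallback sets out from 2 (with 5) and comes back at 8. It replaces the stoichiometric chiral enol borinate and its closed chair by a catalytic Mukaiyama aldol with an open transition state. TMSOTf and Et3N (CH2Cl2, 0 °C) convert 2 into the silyl enol ether F4. F4 adds to 5 at −78 °C in EtCN under 20 mol % of a chiral acyloxyborane. This catalyst is made in situ from BH3·THF and (2S,3S)-2-O-(2,6-diisopropoxybenzoyl)tartaric acid. This catalyst class is syn-selective whatever the enol ether geometry. Work-up with 1 M HCl gives 8.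

**Step 3.** The risk is that the cis-enal isomerises to the trans-enal, which cannot cyclise later. The fallback sets out from 2 and comes back at 8. It installs the cis alkene only after the C–C bond is made. Commercial 4-chlorobut-2-yn-1-ol is oxidised with MnO2 (CH2Cl2, rt) to 4-chlorobut-2-ynal F5, which has no geometry to lose. F5 takes the place of 5 under the step 4 conditions and gives the propargylic alcohol F6. Cis-semihydrogenation (H2 1 atm, Pd/CaCO3 poisoned with Pb(OAc)2, quinoline, EtOAc, 0 °C, stopped at one equivalent) gives 8.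

## Further compounds
F1 | step 5 | [(2Z,4R,5S)-5,7-bis(benzoyloxy)-4-hydroxy-6-oxohept-2-en-1-yl]triphenylphosphonium chloride | O=C(OCC(=O)[C@@H](OC(=O)c1ccccc1)[C@H](O)/C=C\C[P+](c1ccccc1)(c1ccccc1)c1ccccc1)c1ccccc1.[Cl-]
F2 | step 5 | [(5R,6R)-6-(benzoyloxy)-5-hydroxycyclohexa-1,3-dien-1-yl]methyl benzoate | O=C(OCC1=CC=C[C@@H](O)[C@@H]1OC(=O)c1ccccc1)c1ccccc1
F3 | step 5 | 2,3-dioxabicyclo[2.2.2]oct-5-ene endoperoxide of F2, O–O bridge syn to the hydroxyl and anti to the ring benzoate | O=C(OC[C@]12OO[C@H](C=C1)[C@@H](O)[C@@H]2OC(=O)c1ccccc1)c1ccccc1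
F4 | step 4 | (Z)-2-(trimethylsilyloxy)prop-1-ene-1,3-diyl dibenzoate | C[Si](C)(C)O/C(COC(=O)c1ccccc1)=C\OC(=O)c1ccccc1
F5 | step 3 | 4-chlorobut-2-ynal | O=CC#CCCl
F6 | step 3 | (3S,4R)-7-chloro-4-hydroxy-2-oxohept-5-yne-1,3-diyl dibenzoate | O=C(OCC(=O)[C@@H](OC(=O)c1ccccc1)[C@H](O)C#CCCl)c1ccccc1
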